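The runs are simulated for an exercise; noise was put on by code.

With time, target in Sunday's flask at 50 °C rises to a reading of 46.5%, then falls to 31.1% at 3.00 min, where the electrophile reads 8.1%.

| flask | electrophile | nucleophile | protic impurity | temperature | remark | time |
|---|---|---|---|---|---|---|
| Sunday's | 0.050 M | 0.075 M | 0.010 M | 50 °C | the very flask that is asked about, followed so far |  |
| Tuesday's | 0.050 M | 0.075 M | 0.0067 M | 56 °C | run made earlier |  |
| flask | 0.050 M | 0.0750 M | 0.0100 M | 50 °C |  | 4.0 min |

- Sunday's (time / min: target / %, electrophile / %): 0.250: 38.5, 39.0; 0.417: 44.2, 29.5; 0.667: 46.5, 21.8; 0.833: 46.0, 19.0; 1.33: 42.0, 13.4; 2.00: 36.1, 10.2; 3.00: 31.1, 8.1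
- Tuesday's (time / s: target / %, electrophile / %): 10.0: 39.8, 43.1; 12.0: 42.0, 38.7; 20.0: 46.1, 30.2; 25.0: 46.3, 26.5; 40.0: 43.5, 20.5; 60.0: 38.0, 17.3; 90.0: 32.1, 13.9

(standard deviation of a reading: 0.3 percentage points)

- target that was removed still counts
- the earlier runs were read with a standard deviation of 0.3 percentage points
- additions bring no volume worth counting

- south-east: change nothing and wait 8.0 min more
- north-west: at 4.0 min raise the temperature by 15 K, then wait 8.0 min
- north-east: at 4.0 min add nucleophile, 100% of the amount charged, then wait 8.0 min
- south-west: at 4.0 min take out 90% of the target then present, then wait 8.0 min

* target, in percent of the electrophile first charged, at 4.0 min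
* the option that brings most further target ("none" if no option brings more than 2 percentage points) (south-east / north-west / north-east / south-west / none)
* target present, with what was taken out counted in, in percent of the electrophile first charged, after south-east
* target present, with what was taken out counted in, in percent of the electrophile first charged, after north-east

Two of us read these runs differently. The forecast's author sees a loss that continues, “which suggests a nucleophile-independent first-order decay”, and gives 26.5% now, 7% after south-east, 1% after north-east, and as best: none.

I hold that the loss runs back. I take the protic impurity to spend electrophile one for one, 20.0% of the charge, and call whatever else is missing from the readings the reservoir, which I suppose exchanges with target both ways. Over Sunday's first four readings the reservoir grows by 0.214 min⁻¹ of the charge, with target averaging 43.8% and the reservoir 8.75%. Over the last two readings it grows by 0.0710 min⁻¹, with target at 33.6% and the reservoir at 37.3%.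

Ignoring the back step early gives a forward constant of 0.490 min⁻¹, and the late stretch then gives a back constant of 0.251 min⁻¹. Put back in, these become 0.540 min⁻¹ and 0.296 min⁻¹. So the resting share, the part of target plus reservoir that stands as target once the exchange is at equilibrium, is 35.4%, and the approach has a half-life of 0.829 min.

From the pool at 3.00 min, the resting share gives a resting level of target of 25.5%, so I reckon 27.9% at 4.0 min, a little above the forecast. The further 8.0 min is far longer than this half-life. So I estimate about that resting level after waiting, and about 28.3% after adding nucleophile if the electrophile left all became target, and neither estimate is a gain of the 2 percentage points required. Taking out 90% of the target shrinks the pool, but by my reckoning the reservoir refills it, for an estimated gain of 14 points, more than the 2 points required.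

The simulation gives 27.9% now, 24.9% after south-east and 25.8% after north-east. Best is south-west, bringing 14 points.

    nucleophile + acid set free ⇌ protonated nucleophile, settled at all times (K = 15000 M⁻¹, ΔH = 16.0 kJ mol⁻¹)
    electrophile + nucleophile → acid set free + target (k = 0.960 M⁻¹ s⁻¹, Ea = 63.0 kJ mol⁻¹)
    target ⇌ isomer of the product (K = 2.10, k = 0.00850 s⁻¹, Ea = 97.0 kJ mol⁻¹, ΔH = 2.00 kJ mol⁻¹)
    electrophile + protic impurity → quenched substrate (k = 17.0 M⁻¹ s⁻¹, Ea = 44.0 kJ mol⁻¹)
    (constants at 50 °C)

In this flask the target and isomer of the product relax with a half-life of 0.921 min, shorter than the 4.0 min asked about. At 4.00 min target is made at 0.311 of the rate at which it is used up, and it stands at 27.9%, above the 26.0% that the resting share gives for target plus isomer. The forecast's one-way decay suits the early stretch, with isomer at 6.13% against target at 43.8% at 0.400 min.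

For the same flask read at 2.5 min, the same resting level and relaxation give 34.0%. The simulation gives 33.6%.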